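You want to know what stands in the flask after 2.5 h, from a charge of 1.2 M.

| flask | substrate | remark | time |
|---|---|---|---|
| delta | 0.80 M | run made earlier |  |
| theta | 1.8 M | run made earlier |  |
| flask | 1.2 M |  | 2.5 h |

| run | time / h | ring / % | isomer of the product / % |
|---|---|---|---|
| delta | 0.200 | 6.2 | 71.0 |
| delta | 0.417 | 5.2 | 72.9 |
| delta | 0.667 | 5.1 | 71.9 |
| delta | 1.33 | 4.7 | 74.1 |
| delta | 2.50 | 4.5 | 71.7 |
| theta | 0.200 | 4.6 | 54.9 |
| theta | 0.667 | 4.5 | 54.5 |
| theta | 1.33 | 2.9 | 57.8 |
| theta | 2.00 | 3.6 | 58.0 |
| theta | 2.50 | 2.8 | 55.6 |

(readings scatter by 1 percentage point)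

* the ring standing at 2.5 h, as a percentage of the substrate charged
* the isomer of the product standing at 2.5 h, as a percentage of the substrate charged



1. Let s be ring plus isomer of the product, as a share of the substrate charged. In both runs s stays level within scatter from first reading to last, so I average it over time: 77.5 % at 0.80 M and 59.8 % at 1.8 M.

2. Suppose substrate leaves by a first-order route that gives s and a second-order route that gives something unseen. The loss rate over the keeping rate then goes with concentration, so lost over kept should go roughly with the charge c.

3. Test this with m = (1 − s)/(s·c). The runs read 0.364 /M and 0.373 /M, though the charges differ by 2.25 times. Their mean is 0.368 /M, the loss per molar, a kind of selectivity factor.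

4. So I reckon s = 1/(1 + m·c) = 69.4 % for this flask. Ring averages 6.42 % of s over all readings of the runs, the early ones included, and I apply that share at 2.5 h, which gives ring 4.46 % and isomer 64.9 %.

5. The forecast said “The loss grows with concentration, which suggests a bimolecular side path competing with a unimolecular one”, and gave ring 3.8 % and isomer 64.5 %. My ring is higher than the forecast's; the isomer values nearly agree.

The flask gives ring 4.06 % and isomer 65.0 %, so both forecast values hold within the margins.

    2 substrate → open dimer (k = 0.00590 /M/s)
    substrate → ring (k = 0.0210 /s)
    substrate + open dimer → open trimer (k = 0.0970 /M/s)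
    ring ⇌ isomer of the product (K = 16.0, k = 0.00490 /s)

In this flask s is 69.1 %, which makes its loss per molar 0.373 /M, beside the 0.368 /M carried from the runs. The rest stands as open dimer 2.43 % and open trimer 28.5 %. Take a neighbour charged with 0.48 M: the same m gives s = 85.0 %, so ring 5.46 % and isomer 79.5 %. That neighbour gives ring 5.01 % and isomer 80.1 %, with open trimer at 11.4 %.

The earlier runs and the new flask come from a simulation from invented constants; noise was put on by code.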